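**Abbreviations:** geranyl = (2E)-3,7-dimethylocta-2,6-dien-1-yl; MOM = methoxymethyl; TIPS = triisopropylsilyl. Flavonoid numbering (O1, C2, C3, C4, C4a, C5–C8, C8a; rings A, B, C) is used throughout.

## Analysis of the target

CNP0264411.1 is 6-geranylhesperetin, a flavanone. Ring A is a phloroglucinol ring (5-OH, 7-OH, O1 on C8a) with an (E)-geranyl chain at C6, ring C is the dihydropyranone (O1, C2, C3, C4=O, C4a, C8a), and ring B is a 3-hydroxy-4-methoxyphenyl group on C2. C2 (S) is the only stereocentre; the only other stereo-element is the (E)-alkene of the chain, which comes with the geranyl unit. C2 is a benzylic ether carbon β to the ketone, so base opens the O1–C2 bond by retro-oxa-Michael reaction and racemises it. The two trisubstituted alkenes lie between the 5- and 7-hydroxyls and add phenols or solvent under strong protic acid. Three things make the synthesis hard: the absolute configuration of a centre with no neighbouring stereocontrol, the placement of the chain at C6 and not C8 (the two differ only in which ring A oxygen becomes O1), and an end game that spares both C2 and the alkenes. The plan rests on the fact that O1 and C4 sit on adjacent carbons of ring A (C8a and C4a): O1–C8a–C4a–C4 is a latent ortho-quinone methide with C4 at the aldehyde oxidation level, and C2–C3 with ring B is a styrene. Ring C and C2 can therefore be made in one cycloaddition from two simple aromatic compounds.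

## Retrosynthetic reasoning

**17 from 16.** The last disconnection removes the three O-protecting groups: 17 comes from the tris(methoxymethyl) ether 16. Acetals are chosen because they are cleaved under acid, where the O1–C2 bond of a flavanone is stable, whereas base or unbuffered fluoride would open it. The two acetals on ring A are also needed much earlier as directing groups.

**16 from 15 and 14.** Ketone 16 is taken back to the C4-epimeric alcohols 15 and these to the 4-methoxyflavan 14. The C4–O bond is benzylic to a ring with three oxygen donors ortho and para to C4a, so OMe is exchanged for OH by ionisation, and oxidation then gives the ketone. C4 is only a temporary stereocentre. The consequence is that a wrong relative configuration in 14 becomes a wrong absolute configuration in 16, so 14 must be one diastereomer before C4 is made trigonal.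

**14 from 8 and 11.** The central cut removes C3–C4 and O1–C2 together and leads to salicylaldehyde 8 and styrene 11. It is the only cut that divides the molecule into two flat aromatic pieces of similar size and creates the stereocentre in the same step; cutting only one of the two bonds leaves an acyclic chain whose stereocentre has to be made separately. In the forward direction 8 is converted in the flask into its dimethyl acetal 12, ionisation gives the methoxy ortho-quinone methide 13 as an ion pair with a chiral anion, and 11 adds across C4 and O1. An oxocarbenium ion backed by three ring oxygens is a sluggish electrophile, so the acid must be strong and its anion non-nucleophilic. Such an acid is not a weak one; the isolated alkenes and the acetal protecting groups are therefore protected by rate differences and low temperature, not by low acidity. Regiochemistry on ring A follows from 8 having a single free hydroxyl, the one para to the geranyl group.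

**8 from 7.** Aldehyde 8 is cut at the C4a–CHO bond to give phenol 7. Phenol 7 has a mirror plane through C1 and C4, so its two ortho positions are identical and magnesium-mediated ortho-formylation can give only 8. The 6- versus 8-substitution problem is thereby reduced to one requirement: the free hydroxyl of 7 must be the one para to the chain.

**7 from 6, and 6 from 3 and 4.** Phenol 7 comes from silyl ether 6, which is cut at the aryl–CH2 bond into arene 3 and geranyl bromide (4). Attaching the chain to phloroglucinol (1) first and protecting afterwards was rejected. The hydroxyl para to the chain is the unhindered one and would be protected first, which is the opposite of what 7 needs and would lead to the 8-geranyl series. With 3 the regiochemistry is set by mechanism: the carbon between the two acetal oxygens is lithiated (aryllithium 5), the bulky silyl ether neither directs nor permits metalation beside it, and SN2 coupling with 4 keeps the (E)-alkene. This is also why the ring A oxygens carry acetals and not silyl groups.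

**3 from 2 and 1.** Arene 3 is made from 1 through monosilyl ether 2. Because 1 is threefold symmetric there is no regiochemical question, only mono- against polysilylation.

**11 from 10 and 9.** Styrene 11 is cut at its C=C bond to aldehyde 10, the acetal-protected form of isovanillin (9), which already has the 3-hydroxy-4-methoxy pattern of ring B.

## Alternatives that were turned down

**Alternative 1:** Ring A is built last by cutting C4a–C5.
- **Key step:** the enantioenriched dihydropyranone A1, which carries a geranylated β,δ-diketo ester chain on C8a, is treated with Mg(OMe)2 in methanol. The chain is deprotonated, C4a attacks the ester carbon in a Claisen condensation, and enolisation aromatises the new ring to give the mono-MOM flavanone A2.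
- **For it:** the geranyl carbon of the chain becomes C6 by construction, so no ring A oxygens need to be told apart, ring A needs no protecting groups, and only one acetal remains to be removed. On regiochemistry and protecting-group count it is stronger than the chosen route.
- **Against it:** C2 must be installed beforehand and then survive magnesium methoxide in methanol. A 5,7-dihydroxyflavanone opens at O1–C2 through its C3 enolate in exactly such a medium, so A2 is at risk of racemising as it forms. A1 also has several acidic positions (C3, C8 and the doubly activated CH that bears the chain) and must be assembled linearly by acylation of a sensitive diketo ester.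
- **Comparison:** the chosen route buys ring A instead of building it, is convergent, and creates C2 under acid without ever exposing it to base.

**Alternative 2:** Ring C is closed at C2–C3 by carbene C–H insertion.
- **Key step:** diazoketone A3, an aryl diazomethyl ketone with the ring B benzyl ether on the ortho oxygen, is decomposed with the appropriate enantiomer of Rh2(PTTL)4, dirhodium tetrakis[N-phthaloyl-tert-leucinate] (divalent rhodium). The carbene at C3 inserts into the O–CH2 C–H bond to give the tris(silyl) flavanone A4.
- **For it:** the C–H bond is activated by both oxygen and aryl, and the product is already at the ketone oxidation level. Only desilylation with buffered fluoride remains, which is a shorter and gentler end game than the chosen one.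
- **Against it:** the carbene is acceptor-only and sits next to an ether oxygen, so oxonium ylide formation and [1,2]-benzyl shift with ring contraction compete. The two nucleophilic trisubstituted alkenes and the electron-rich rings invite cyclopropanation and arene addition. Six-membered insertion is less favoured than five-membered, and the high enantioselectivity of this catalyst class is established for donor/acceptor carbenes. A3 also needs the same differentiation of ring A oxygens and a di-ortho-substituted aroyl diazomethane.
- **Comparison:** the electrophile of the chosen route, an oxocarbenium ion, is selective for the styrene and ignores isolated alkenes.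

**Alternative 3:** Ring C is closed at O1–C8a.
- **Key step:** the bromoaryl 1,3-diol A5 is heated with CuI, 3,4,7,8-tetramethyl-1,10-phenanthroline and Cs2CO3 (monovalent copper). The hydroxyl on C2 is arylated intramolecularly to give the flavan-4-ol A6, which is the cis epimer of 15 and would be finished as in steps 10 and 11.
- **For it:** every reaction is known, C2 is set earlier by established asymmetric carbonyl chemistry and is not touched by the C–O coupling, and the position of bromine fixes the regiochemistry. In predictability of stereocontrol it is stronger than the chosen route.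
- **Against it:** A5 contains a pentasubstituted, electron-rich bromoarene that is slow in oxidative addition. The nucleophile is a secondary benzylic alcohol held at high temperature with carbonate, where dehydration competes. Two stereocentres must be controlled although one is discarded, and the acyclic chain is built linearly, giving the longest sequence of all.
- **Comparison:** the chosen route forms both ring C bonds and C2 in one convergent step and reaches the same flavan-4-ol stage in fewer operations.

Key step: step 8

## Route

Assumption: the sense of induction of the new step 8 cannot be derived from precedent; the catalyst enantiomer that delivers the (2S) series is identified in a first screen, and the route is written for it.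

Step 1
Reactants: 1 phloroglucinol (benzene-1,3,5-triol)
Product: 2 5-(triisopropylsilyloxy)benzene-1,3-diol
Conditions: TIPSCl (1 equiv), imidazole, DMF, 0 °C → rt; 1 in threefold excess
Reagents that add atoms: chlorotriisopropylsilane, CC(C)[Si](Cl)(C(C)C)C(C)C
Why: Silyl ether formation on a threefold-symmetric triol: all hydroxyls are equivalent, so only mono- against bis-silylation has to be controlled, which the excess of cheap 1 should do. The bulky group is chosen because it neither directs nor permits lithiation beside it.

Step 2
Reactants: 2 5-(triisopropylsilyloxy)benzene-1,3-diol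
Product: 3 [3,5-bis(methoxymethoxy)phenoxy]triisopropylsilane
Conditions: MOMCl, iPr2NEt, CH2Cl2, 0 °C → rt
Reagents that add atoms: chloromethyl methyl ether, COCCl
Why: Standard acetal protection of phenols by O-alkylation with an α-chloro ether. The two MOM oxygens are the directing groups for step 3 and should survive base, fluoride and mild acid.

Step 3
Reactants: 3 [3,5-bis(methoxymethoxy)phenoxy]triisopropylsilane; 4 geranyl bromide
Product: 6 [4-geranyl-3,5-bis(methoxymethoxy)phenoxy]triisopropylsilane, via aryllithium 5 (not isolated)
Conditions: n-BuLi, THF, 0 °C; CuI (10 mol %), 4, −78 °C → rt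
Reagents that add atoms: none
Why: Directed ortho-metalation: the carbon between the two MOM ethers is the most acidic and doubly chelated, while the positions next to the silyl ether are shielded, so 5 should form regiospecifically. Copper-catalysed SN2 coupling with the primary allylic bromide keeps the (E)-alkene and places the chain para to the silyloxy group.

Step 4
Reactants: 6 [4-geranyl-3,5-bis(methoxymethoxy)phenoxy]triisopropylsilane
Product: 7 4-geranyl-3,5-bis(methoxymethoxy)phenol
Conditions: Bu4NF, THF, 0 °C; aq. NH4Cl
Reagents that add atoms: none
Why: Fluoride cleavage of an aryl silyl ether; acetals and alkenes are inert. The product is a mirror-symmetric phenol whose only free hydroxyl is para to the geranyl group.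

Step 5
Reactants: 7 4-geranyl-3,5-bis(methoxymethoxy)phenol
Product: 8 5-geranyl-2-hydroxy-4,6-bis(methoxymethoxy)benzaldehyde
Conditions: MgCl2, Et3N, (CH2O)n, MeCN, 80 °C
Reagents that add atoms: formaldehyde (from paraformaldehyde), C=O
Why: Magnesium-mediated ortho-formylation of a phenol (Casnati–Skattebøl conditions): the magnesium phenoxide delivers formaldehyde only ortho to the free hydroxyl, and a second equivalent oxidises the benzylic alkoxide by hydride transfer. The two ortho positions are equivalent, so a single salicylaldehyde should result, with the aldehyde carbon as the future C4 and the free hydroxyl as the future O1.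

Step 6
Reactants: 9 isovanillin (3-hydroxy-4-methoxybenzaldehyde)
Product: 10 4-methoxy-3-(methoxymethoxy)benzaldehyde
Conditions: MOMCl, iPr2NEt, CH2Cl2, 0 °C → rt
Reagents that add atoms: chloromethyl methyl ether, COCCl
Why: Acetal protection of the phenol by O-alkylation; the aldehyde is not affected.

Step 7
Reactants: 10 4-methoxy-3-(methoxymethoxy)benzaldehyde
Product: 11 4-ethenyl-1-methoxy-2-(methoxymethoxy)benzene
Conditions: Ph3PCH3Br, KOtBu, THF, 0 °C → rt
Reagents that add atoms: methylenetriphenylphosphorane (made in the flask from Ph3PCH3Br and KOtBu), C=P(c1ccccc1)(c1ccccc1)c1ccccc1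
Why: Wittig methylenation of an aromatic aldehyde with a non-stabilised ylide. It gives the styrene that carries ring B, C2 and C3; the product is used fresh because it polymerises readily.

Step 8
Reactants: 8 5-geranyl-2-hydroxy-4,6-bis(methoxymethoxy)benzaldehyde; 11 4-ethenyl-1-methoxy-2-(methoxymethoxy)benzene
Product: 14 (2S,4S)-6-geranyl-4-methoxy-2-[4-methoxy-3-(methoxymethoxy)phenyl]-5,7-bis(methoxymethoxy)chromane (2,4-cis), via dimethyl acetal 12 (not isolated), via methoxy ortho-quinone methide 13 (not isolated)
Conditions: IDPi HN[P(=NSO2CF3)(O2C20H10Ar2)]2, Ar = 3,5-(CF3)2C6H3, from BINOL (5 mol %, catalyst enantiomer giving the drawn configuration), HC(OMe)3 (1.2 equiv), 11 (3 equiv), 5 Å MS, toluene, −40 °C, slow addition of 8; Et3N quench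
Reagents that add atoms: trimethyl orthoformate, COC(OC)OC
Why: Proposed new method: acid-catalysed acetalisation of 8 gives 12, which loses methanol to the 4-methoxy ortho-quinone methide 13, present as its O-protonated form, an aryl oxocarbenium ion paired with the chiral imidodiphosphorimidate anion and hydrogen-bonded to it through the phenol. The terminal CH2 of 11 adds to the methide carbon (C3–C4) and the resulting benzylic cation, stabilised by the para-methoxy group of ring B, is captured by the phenol oxygen (O1–C2); ring C is thus closed as a six-membered ring in a stepwise inverse-demand [4+2] whose second event is a 6-exo-trig attack of oxygen on the quinoid form of the cation. The closest known reactions are the achiral-acid three-component synthesis of 4-alkoxychromans from salicylaldehydes, orthoformates and electron-rich alkenes, and chiral phosphoric acid [4+2] reactions of ortho-quinone methides with styrenes; an enantioselective version with an alkoxy-substituted methide is not known. C4 is set by the face of the oxocarbenium ion that the confined anion leaves open, and C2 by ring closure inside the same ion pair through a half-chair with the aryl group equatorial, expected to place it cis to the methoxy group as in the achiral reactions. The step needs Markovnikov regiochemistry, which the polarity of both partners provides, and closure through the oxygen para to the geranyl group, which is the only free one. It also needs chemoselectivity for the benzaldehyde acetal over three formaldehyde acetals and two isolated alkenes; this rests on kinetics and not on a weak acid, because the catalyst is strong but levelled by acetal, orthoformate and methanol, and ionisation of a trioxygenated benzaldehyde acetal is far faster at −40 °C in toluene than ionisation of a MOM ether or protonation of a trisubstituted alkene. Excess 11 and slow addition of 8 keep the electron-rich ring A of acetal and product from competing as a nucleophile. Any trans isomer is removed by chromatography here, because after step 10 it would count as the wrong enantiomer.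

Step 9
Reactants: 14 (2S,4S)-6-geranyl-4-methoxy-2-[4-methoxy-3-(methoxymethoxy)phenyl]-5,7-bis(methoxymethoxy)chromane
Product: 15 (2S,4RS)-6-geranyl-2-[4-methoxy-3-(methoxymethoxy)phenyl]-5,7-bis(methoxymethoxy)chroman-4-ol (both C4 epimers)
Conditions: pyridinium p-toluenesulfonate (10 mol %), THF/H2O 4:1, rt
Reagents that add atoms: water, O
Why: SN1 solvolysis of a benzylic methyl ether: the C4 cation is stabilised by O1, O5 and O7 of ring A, so a pyridinium salt should suffice and the MOM acetals and alkenes stay intact. Water adds from either face, which does not matter because C4 becomes a carbonyl carbon, and C2 takes no part.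

Step 10
Reactants: 15 (2S,4RS)-6-geranyl-2-[4-methoxy-3-(methoxymethoxy)phenyl]-5,7-bis(methoxymethoxy)chroman-4-ol
Product: 16 (2S)-6-geranyl-2-[4-methoxy-3-(methoxymethoxy)phenyl]-5,7-bis(methoxymethoxy)chroman-4-one
Conditions: Dess–Martin periodinane, NaHCO3, CH2Cl2, 0 °C → rt
Reagents that add atoms: none
Why: Dess–Martin oxidation of a secondary benzylic alcohol to the aryl ketone under buffered, non-basic conditions. Both C4 epimers converge on one ketone, and C2, which is not α to the carbonyl, is not touched.

Step 11
Reactants: 16 (2S)-6-geranyl-2-[4-methoxy-3-(methoxymethoxy)phenyl]-5,7-bis(methoxymethoxy)chroman-4-one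
Product: 17 (2S)-6-geranyl-5,7-dihydroxy-2-(3-hydroxy-4-methoxyphenyl)chroman-4-one (CNP0264411.1)
Conditions: HCl (2 M) in MeOH/H2O 9:1, 45 °C; NaHCO3 quench
Reagents that add atoms: none
Why: Acid-catalysed transacetalisation of the three aryl MOM ethers to the solvent (acetal cleavage), the usual unmasking of prenylated flavanones. Acid is used because the flavanone opens at O1–C2 and racemises under base but not under mild acid, and the temperature is kept low to spare the geranyl alkenes.

## Compound list

1 | phloroglucinol (benzene-1,3,5-triol) | Oc1cc(O)cc(O)c1 | starting material
2 | 5-(triisopropylsilyloxy)benzene-1,3-diol | Oc1cc(O)cc(O[Si](C(C)C)(C(C)C)C(C)C)c1 | intermediate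
3 | [3,5-bis(methoxymethoxy)phenoxy]triisopropylsilane | COCOc1cc(OCOC)cc(O[Si](C(C)C)(C(C)C)C(C)C)c1 | intermediate
4 | geranyl bromide, (2E)-1-bromo-3,7-dimethylocta-2,6-diene | BrC/C=C(\C)CCC=C(C)C | starting material
5 | [2,6-bis(methoxymethoxy)-4-(triisopropylsilyloxy)phenyl]lithium (not isolated) | [Li]c1c(OCOC)cc(O[Si](C(C)C)(C(C)C)C(C)C)cc1OCOC | intermediate
6 | [4-geranyl-3,5-bis(methoxymethoxy)phenoxy]triisopropylsilane, (E)-alkene | COCOc1cc(O[Si](C(C)C)(C(C)C)C(C)C)cc(OCOC)c1C/C=C(\C)CCC=C(C)C | intermediate
7 | 4-geranyl-3,5-bis(methoxymethoxy)phenol, (E)-alkene | COCOc1cc(O)cc(OCOC)c1C/C=C(\C)CCC=C(C)C | intermediate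
8 | 5-geranyl-2-hydroxy-4,6-bis(methoxymethoxy)benzaldehyde, (E)-alkene | O=Cc1c(O)cc(OCOC)c(C/C=C(\C)CCC=C(C)C)c1OCOC | intermediate
9 | isovanillin (3-hydroxy-4-methoxybenzaldehyde) | COc1ccc(C=O)cc1O | starting material
10 | 4-methoxy-3-(methoxymethoxy)benzaldehyde | COCOc1cc(C=O)ccc1OC | intermediate
11 | 4-ethenyl-1-methoxy-2-(methoxymethoxy)benzene | C=Cc1ccc(OC)c(OCOC)c1 | intermediate
12 | 2-(dimethoxymethyl)-4-geranyl-3,5-bis(methoxymethoxy)phenol, (E)-alkene (not isolated) | COC(OC)c1c(O)cc(OCOC)c(C/C=C(\C)CCC=C(C)C)c1OCOC | intermediate
13 | 4-geranyl-6-(methoxymethylidene)-3,5-bis(methoxymethoxy)cyclohexa-2,4-dien-1-one, (E)-geranyl alkene, methide geometry not defined, reacts as its O-protonated ion pair (not isolated) | COC=C1C(=O)C=C(OCOC)C(C/C=C(\C)CCC=C(C)C)=C1OCOC | intermediate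
14 | (2S,4S)-6-geranyl-4-methoxy-2-[4-methoxy-3-(methoxymethoxy)phenyl]-5,7-bis(methoxymethoxy)chromane, 2,4-cis | COc1ccc([C@@H]2C[C@H](OC)c3c(cc(OCOC)c(C/C=C(\C)CCC=C(C)C)c3OCOC)O2)cc1OCOC | intermediate
15 | (2S,4RS)-6-geranyl-2-[4-methoxy-3-(methoxymethoxy)phenyl]-5,7-bis(methoxymethoxy)chroman-4-ol, both C4 epimers | COc1ccc([C@@H]2CC(O)c3c(cc(OCOC)c(C/C=C(\C)CCC=C(C)C)c3OCOC)O2)cc1OCOC | intermediate
16 | (2S)-6-geranyl-2-[4-methoxy-3-(methoxymethoxy)phenyl]-5,7-bis(methoxymethoxy)chroman-4-one | COc1ccc([C@@H]2CC(=O)c3c(cc(OCOC)c(C/C=C(\C)CCC=C(C)C)c3OCOC)O2)cc1OCOC | intermediate
17 | (2S)-6-geranyl-5,7-dihydroxy-2-(3-hydroxy-4-methoxyphenyl)chroman-4-one, 6-geranylhesperetin (CNP0264411.1) | COc1ccc([C@@H]2CC(=O)c3c(cc(O)c(C/C=C(\C)CCC=C(C)C)c3O)O2)cc1O | target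

**Total step count:** 11.
**Longest linear sequence:** 9 steps (steps 1–5 and 8–11); steps 6 and 7 form the second branch.

## Steps least certain to work

**Step 8 (key step, new method).**
- What may go wrong: weak discrimination between H and OMe on the oxocarbenium carbon, or ring closure to the trans isomer. Both end as the wrong configuration at C2 once C4 is oxidised. Friedel–Crafts attack by the electron-rich ring A of acetal or product and cationic oligomerisation of the styrene can also consume material, because both are nucleophiles of similar strength to the intended one.
- Fallback (known chemistry), from 8 and 11 back to 16: the annulation is run with an achiral acid, diphenyl phosphate (PhO)2P(O)OH, and trimethyl orthoformate in CH2Cl2, the known three-component 4-alkoxychroman synthesis. It gives the racemic 4-methoxyflavan, racemic 6-geranyl-4-methoxy-2-[4-methoxy-3-(methoxymethoxy)phenyl]-5,7-bis(methoxymethoxy)chromane F1, as a diastereomer mixture whose ratio no longer matters. Solvolysis and oxidation as in steps 9 and 10 give the racemic chroman-4-ol F2 and the racemic chroman-4-one F3. F3 is then resolved by asymmetric transfer hydrogenation with RuCl(p-cymene)[(R,R)-TsNCH(Ph)CH(Ph)NH2] and HCO2H/Et3N, a kinetic resolution known for flavanones. The (2R)-ketone should be reduced to the (2R,4R)-cis-chroman-4-ol F4 and the (2S)-ketone, which is 16, left behind. At most half of the material is usable, and the sense of the resolution is assigned by analogy with 4-chromanone and has to be confirmed.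

**Step 9.**
- What may go wrong: the C4 cation may lose a proton from C3 (elimination to the C3–C4 alkene) or be captured by ring A of a second molecule (oligomerisation) instead of by water, because it is long-lived and the ring is nucleophilic at C8.
- Fallback, from 14 directly to 16: oxidation with 2,3-dichloro-5,6-dicyano-1,4-benzoquinone in CH2Cl2/pH 7 buffer, the known oxidative cleavage of electron-rich benzylic ethers. Hydride abstraction from C4 gives the oxocarbenium ion, water adds, and the hemiketal loses methanol, so no free C4 cation and no separate oxidation are needed.

**Step 11.**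
- What may go wrong: protonation of the geranyl alkenes with cyclisation onto the freed 5- or 7-hydroxyl or addition of methanol, and slow opening of the O1–C2 bond on prolonged heating, since ring B carries a para-methoxy group.
- Fallback, from 16 to 17: the acetals are exchanged for silyl ethers without protic acid. Me3SiOTf and 2,2'-bipyridyl in CH2Cl2 at 0 °C, a known transformation of aryl MOM ethers, should give (2S)-6-geranyl-2-[4-methoxy-3-(trimethylsilyloxy)phenyl]-5,7-bis(trimethylsilyloxy)chroman-4-one F5, which is hydrolysed with water at neutral pH to 17.

**Step 5.**
- What may go wrong: incomplete formylation at a position flanked by OH and OMOM, or condensation of the very electron-rich phenol with formaldehyde to diarylmethanes.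
- Fallback, from 6 to 8: a second directed metalation of 6 (n-BuLi, THF, −20 °C, at the carbon between OMOM and OSi) with DMF quench gives 3-geranyl-2,4-bis(methoxymethoxy)-6-(triisopropylsilyloxy)benzaldehyde F6, and Bu4NF then frees the phenol to give 8. The temperature is kept low to avoid O-to-C silyl migration in the aryllithium.

## Further compounds

F1 | step 8 | racemic 6-geranyl-4-methoxy-2-[4-methoxy-3-(methoxymethoxy)phenyl]-5,7-bis(methoxymethoxy)chromane, diastereomer mixture | COc1ccc(C2CC(OC)c3c(cc(OCOC)c(C/C=C(\C)CCC=C(C)C)c3OCOC)O2)cc1OCOC
F2 | step 8 | racemic 6-geranyl-2-[4-methoxy-3-(methoxymethoxy)phenyl]-5,7-bis(methoxymethoxy)chroman-4-ol, diastereomer mixture | COc1ccc(C2CC(O)c3c(cc(OCOC)c(C/C=C(\C)CCC=C(C)C)c3OCOC)O2)cc1OCOC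
F3 | step 8 | racemic 6-geranyl-2-[4-methoxy-3-(methoxymethoxy)phenyl]-5,7-bis(methoxymethoxy)chroman-4-one | COc1ccc(C2CC(=O)c3c(cc(OCOC)c(C/C=C(\C)CCC=C(C)C)c3OCOC)O2)cc1OCOC
F4 | step 8 | (2R,4R)-6-geranyl-2-[4-methoxy-3-(methoxymethoxy)phenyl]-5,7-bis(methoxymethoxy)chroman-4-ol, 2,4-cis | COc1ccc([C@H]2C[C@@H](O)c3c(cc(OCOC)c(C/C=C(\C)CCC=C(C)C)c3OCOC)O2)cc1OCOC
F0 | step 9 | none | none
F5 | step 11 | (2S)-6-geranyl-2-[4-methoxy-3-(trimethylsilyloxy)phenyl]-5,7-bis(trimethylsilyloxy)chroman-4-one | COc1ccc([C@@H]2CC(=O)c3c(cc(O[Si](C)(C)C)c(C/C=C(\C)CCC=C(C)C)c3O[Si](C)(C)C)O2)cc1O[Si](C)(C)C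
F6 | step 5 | 3-geranyl-2,4-bis(methoxymethoxy)-6-(triisopropylsilyloxy)benzaldehyde, (E)-alkene | O=Cc1c(O[Si](C(C)C)(C(C)C)C(C)C)cc(OCOC)c(C/C=C(\C)CCC=C(C)C)c1OCOC
A1 | alternative 1 | methyl 2-geranyl-4-{(2S)-2-[4-methoxy-3-(methoxymethoxy)phenyl]-4-oxo-3,4-dihydro-2H-pyran-6-yl}-3-oxobutanoate | COC(=O)C(C/C=C(\C)CCC=C(C)C)C(=O)CC1=CC(=O)C[C@@H](c2ccc(OC)c(OCOC)c2)O1
A2 | alternative 1 | (S)-6-geranylhesperetin 3'-O-methoxymethyl ether | COc1ccc([C@@H]2CC(=O)c3c(cc(O)c(C/C=C(\C)CCC=C(C)C)c3O)O2)cc1OCOC
A3 | alternative 2 | 2-diazo-1-{3-geranyl-6-[4-methoxy-3-(tert-butyldimethylsilyloxy)benzyloxy]-2,4-bis(tert-butyldimethylsilyloxy)phenyl}ethanone | [N-]=[N+]=CC(=O)c1c(OCc2ccc(OC)c(O[Si](C)(C)C(C)(C)C)c2)cc(O[Si](C)(C)C(C)(C)C)c(C/C=C(\C)CCC=C(C)C)c1O[Si](C)(C)C(C)(C)C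
A4 | alternative 2 | (S)-6-geranylhesperetin tris(tert-butyldimethylsilyl) ether | COc1ccc([C@@H]2CC(=O)c3c(cc(O[Si](C)(C)C(C)(C)C)c(C/C=C(\C)CCC=C(C)C)c3O[Si](C)(C)C(C)(C)C)O2)cc1O[Si](C)(C)C(C)(C)C
A5 | alternative 3 | (1S,3S)-1-[2-bromo-5-geranyl-4,6-bis(methoxymethoxy)phenyl]-3-[4-methoxy-3-(methoxymethoxy)phenyl]propane-1,3-diol | COc1ccc([C@@H](O)C[C@H](O)c2c(Br)cc(OCOC)c(C/C=C(\C)CCC=C(C)C)c2OCOC)cc1OCOC
A6 | alternative 3 | (2S,4S)-6-geranyl-5,7,3'-tris(methoxymethoxy)-4'-methoxyflavan-4-ol | COc1ccc([C@@H]2C[C@H](O)c3c(cc(OCOC)c(C/C=C(\C)CCC=C(C)C)c3OCOC)O2)cc1OCOC
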